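**Assumptions**
- The presumed biosynthesis is taken as (a) attack of the C10=C11 alkene on a C1–C3 allyl cation of a 14-membered, cembranoid-type carbocycle, which closes C1–C10 and so forms ring A and the ten-membered ring together, and (b) hemiketalisation of C7–OH onto the C4 ketone.
- Late intermediates are described with eunicellane locants: ring A = C1, C10–C14; ten-membered ring = C1–C10; C15 = CH2O on C3; C16 = CH3 on C7; isopropyl on C14. The target is 1S,4R,7S,8S,10R,14R, 2Z.
- The auxiliary and catalyst enantiomers named are those predicted by the usual facial models; if a sense of induction is found reversed, the mirror-image reagent (equally available) is used.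

**Retrosynthetic overview**
1. Target ⇐ TBS ether 31 ⇐ lactol 26: C8 acylation pulls the pyranose over to the furanose, so the oxa-bridge is closed last by C7–OH → C4=O hemiketalisation.
2. 26 ⇐ furan 23: the furan is a masked (Z)-ene-1,4-dione; oxidative unveiling, then MeLi puts C16 on C7.
3. 23 ⇐ 14-membered (2,5)-furanophane 19: transannular cation–olefin closure of C1–C10 forms ring A and the ten-membered ring in one step and sets C1 and C10 from C14.
4. 19 ⇐ acyclic diene 18 (ring-closing metathesis) ⇐ furan alcohol 12 + Weinreb amide 14 + vinylmagnesium bromide.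
5. 12 ⇐ furfural (C8 by asymmetric propargylation) + iodide 7 (C14 by auxiliary-controlled conjugate vinylation) + MeMgBr (Z-C10=C11 by syn-carbometalation). Ring order: 14-membered carbocycle → ring A and ten-membered ring together → transient pyranose → oxa-bridged dihydrofuran.

**Route**

Step 1
Reactants: 1 (E)-4-methylpent-2-enoic acid; 2 (R)-4-benzyl-1,3-oxazolidin-2-one
Product: 4 (R)-4-benzyl-3-[(E)-4-methylpent-2-enoyl]-1,3-oxazolidin-2-one, via mixed pivalic anhydride 3 (not isolated)
Conditions: PivCl, Et3N, THF, −20 °C; then LiCl, 2, −20 °C → rt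
Reagents that add atoms: none
Why: One-pot mixed-anhydride N-acylation of the Evans auxiliary, in which the lithium-activated oxazolidinone attacks the less hindered enoyl carbonyl of 3.

Step 2
Reactants: 4 (R)-4-benzyl-3-[(E)-4-methylpent-2-enoyl]-1,3-oxazolidin-2-one
Product: 5 (R)-4-benzyl-3-[(3R)-3-(propan-2-yl)pent-4-enoyl]-1,3-oxazolidin-2-one
Conditions: CH2=CHMgBr (2 equiv), CuBr·SMe2 (30 mol %), THF/Me2S, −40 → −15 °C; then H2O
Reagents that add atoms: vinylmagnesium bromide, C=C[Mg]Br
Why: Auxiliary-controlled copper-mediated conjugate addition to the magnesium-chelated syn-s-cis imide, with vinyl delivered to the β-face opposite the benzyl group, which sets C14 as R.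

Step 3
Reactants: 5 (R)-4-benzyl-3-[(3R)-3-(propan-2-yl)pent-4-enoyl]-1,3-oxazolidin-2-one
Product: 6 (3R)-3-(propan-2-yl)pent-4-en-1-ol
Conditions: LiBH4, THF, 0 °C → rt; aqueous work-up
Reagents that add atoms: none
Why: Reductive cleavage of the N-acyl oxazolidinone at the exocyclic carbonyl, which releases the primary alcohol and the recoverable auxiliary without touching the β-stereocentre.

Step 4
Reactants: 6 (3R)-3-(propan-2-yl)pent-4-en-1-ol
Product: 7 (3R)-5-iodo-3-(propan-2-yl)pent-1-ene
Conditions: I2, PPh3, imidazole, CH2Cl2, 0 °C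
Reagents that add atoms: iodine, II
Why: Appel-type (Garegg–Samuelsson) iodination of an unhindered primary alcohol by SN2 displacement of the alkoxyphosphonium ion.

Step 5
Reactants: 8 furan-2-carbaldehyde (furfural)
Product: 9 (1S)-1-(furan-2-yl)but-3-yn-1-ol
Conditions: allenyl-B(pin), (S)-TRIP phosphoric acid (5 mol %), 4 Å MS, toluene, −20 °C; aqueous work-up
Reagents that add atoms: allenylboronic acid pinacol ester, C=C=CB1OC(C)(C)C(C)(C)O1
Why: Chiral phosphoric acid-catalysed propargylation through a closed six-membered SE2' transition state, in which the catalyst pocket selects one aldehyde face and sets C8 as S.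

Step 6
Reactants: 9 (1S)-1-(furan-2-yl)but-3-yn-1-ol; 7 (3R)-5-iodo-3-(propan-2-yl)pent-1-ene
Product: 11 (1S,7R)-1-(furan-2-yl)-7-(propan-2-yl)non-8-en-3-yn-1-ol, via dilithio dianion 10 (not isolated)
Conditions: n-BuLi (2.05 equiv), THF, −78 °C; then 7, DMPU, −78 °C → rt; then H2O
Reagents that add atoms: none
Why: Acetylide alkylation, in which the soft acetylide carbon of the alkoxide/acetylide dianion displaces the unbranched primary iodide by SN2 while the lithium alkoxide stays unreactive.

Step 7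
Reactants: 11 (1S,7R)-1-(furan-2-yl)-7-(propan-2-yl)non-8-en-3-yn-1-ol
Product: 12 (1S,3Z,7R)-1-(furan-2-yl)-4-methyl-7-(propan-2-yl)nona-3,8-dien-1-ol
Conditions: MeMgBr (4 equiv), Fe(acac)3 (20 mol %), THF, −20 → 0 °C; then H2O
Reagents that add atoms: methylmagnesium bromide, C[Mg]Br
Why: Alkoxide-directed iron-catalysed syn-carbomagnesiation of the homopropargylic alcohol places methyl on the distal carbon (C11) and magnesium, then hydrogen, on C10, so that C9 and C12 end up cis (Z).

Step 8
Reactants: 13 ethyl 2-[(tert-butyldimethylsilyl)oxy]acetate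
Product: 14 2-[(tert-butyldimethylsilyl)oxy]-N-methoxy-N-methylacetamide
Conditions: MeNH(OMe)·HCl, iPrMgCl, THF, −20 → 0 °C; aqueous work-up
Reagents that add atoms: N,O-dimethylhydroxylamine hydrochloride, CNOC.Cl
Why: Direct ester-to-Weinreb-amide conversion by the chloromagnesium amide, whose chelated tetrahedral adduct prevents over-addition.

Step 9
Reactants: 12 (1S,3Z,7R)-1-(furan-2-yl)-4-methyl-7-(propan-2-yl)nona-3,8-dien-1-ol; 14 2-[(tert-butyldimethylsilyl)oxy]-N-methoxy-N-methylacetamide
Product: 16 2-[(tert-butyldimethylsilyl)oxy]-1-{5-[(1S,3Z,7R)-1-hydroxy-4-methyl-7-(propan-2-yl)nona-3,8-dien-1-yl]furan-2-yl}ethan-1-one, via dilithio dianion 15 (not isolated)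
Conditions: n-BuLi (2.2 equiv), THF, −78 → 0 °C; then 14, −78 °C; then H2O
Reagents that add atoms: none
Why: After O-deprotonation the only acidic ring position is the free furan α-CH, and the resulting 5-lithiofuran is acylated once by the Weinreb amide (Weinreb ketone synthesis).

Step 10
Reactants: 16 2-[(tert-butyldimethylsilyl)oxy]-1-{5-[(1S,3Z,7R)-1-hydroxy-4-methyl-7-(propan-2-yl)nona-3,8-dien-1-yl]furan-2-yl}ethan-1-one
Product: 18 (1S,3Z,7R)-1-{5-[(2RS)-1-[(tert-butyldimethylsilyl)oxy]-2-hydroxybut-3-en-2-yl]furan-2-yl}-4-methyl-7-(propan-2-yl)nona-3,8-dien-1-yl acetate, via bis(bromomagnesium) dialkoxide 17 (not isolated)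
Conditions: CH2=CHMgBr (3 equiv), THF, −78 → −20 °C; then Ac2O (3 equiv), −20 → 0 °C; aq NaHCO3
Reagents that add atoms: vinylmagnesium bromide, C=C[Mg]Br; acetic anhydride, CC(=O)OC(C)=O
Why: Grignard 1,2-addition to the chelating α-silyloxy ketone, then in-flask acetylation of the secondary C8 alkoxide only (the hindered tertiary alkoxide is inert at 0 °C); the C3 carbinol is a mixture of epimers, which does not matter because C3 is ionised in step 12.

Step 11
Reactants: 18 (1S,3Z,7R)-1-{5-[(2RS)-1-[(tert-butyldimethylsilyl)oxy]-2-hydroxybut-3-en-2-yl]furan-2-yl}-4-methyl-7-(propan-2-yl)nona-3,8-dien-1-yl acetate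
Product: 19 14-membered (2,5)-furanophane (1E,10Z,8S,14R; 3RS) carrying C3 OH, C15 OTBS, C8 OAc
Conditions: second-generation Grubbs catalyst RuCl2(=CHPh)(PCy3)(H2IMes) (10 mol %), toluene, 1 mM, 60 °C
Reagents that add atoms: none
Why: Ring-closing metathesis of the two monosubstituted vinyl groups (the trisubstituted alkene and the furan are inert) gives the unstrained 14-membered ring with the E C1=C2 alkene, helped by the free allylic hydroxyl.

Step 12
Reactants: 19 14-membered (2,5)-furanophane (1E,10Z,8S,14R; 3RS) carrying C3 OH, C15 OTBS, C8 OAc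
Product: 22 furan-bridged tricycle (1S,2Z,8S,10R,14R) carrying C8 OAc plus C15 OTBS, via allyl cation 20 (not isolated), via ring-A tertiary cation 21 (not isolated)
Conditions: Sc(OTf)3 (5 mol %), (CF3)2CHOH/CH2Cl2 1:4, 2 mM, −40 → −10 °C; Et3N quench
Reagents that add atoms: none
Why: Proposed new method: ionisation of the tertiary furyl- and vinyl-stabilised carbinol gives allyl cation 20, whose C1 terminus is attacked across the ring by the C10=C11 alkene through a chair six-membered transition state (isopropyl and C1–C2 equatorial, C9 axial because the alkene is Z), which sets C1 and C10 from C14 and forms ring A and the ten-membered ring at once, after which cation 21 loses the axial C12 proton to give C11=C12 (the C8 acetate keeps that oxygen from capturing 21 as a tetrahydrofuran); the closest known reaction types are cation–olefin cyclisations started from tertiary allylic alcohols and acid-induced transannular cyclisations of cembranoids.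

Step 13
Reactants: 22 furan-bridged tricycle (1S,2Z,8S,10R,14R) carrying C8 OAc plus C15 OTBS
Product: 23 furan-bridged tricycle (1S,2Z,8S,10R,14R) carrying C8 OH plus C15 OTBS
Conditions: K2CO3 (0.3 equiv), MeOH, 0 °C → rt
Reagents that add atoms: none
Why: Base-catalysed transesterification removes the acetate under conditions that leave the primary TBS ether, the furan and the alkenes untouched.

Step 14
Reactants: 23 furan-bridged tricycle (1S,2Z,8S,10R,14R) carrying C8 OH plus C15 OTBS
Product: 25 bridged 6-hydroxy-2H-pyran-3(6H)-one (1S,4S,8S,10R,14R): C7 ketone, C5=C6, C4 lactol bridged by O to C8, via cis-enedione 24 (not isolated)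
Conditions: VO(acac)2 (5 mol %), t-BuOOH (1.5 equiv), CH2Cl2, 0 °C
Reagents that add atoms: tert-butyl hydroperoxide, CC(C)(C)OO
Why: Achmatowicz rearrangement in which the vanadium alkoxide of the furfuryl C8–OH directs oxidation to the furan (not to the remote C11=C12 or the protected allylic alkene), and the resulting Z-enedione 24 is closed by C8–OH onto C4, the lactol configuration being fixed by the carbocyclic bridge.

Step 15
Reactants: 25 bridged 6-hydroxy-2H-pyran-3(6H)-one (1S,4S,8S,10R,14R)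
Product: 26 bridged pyranose lactol (1S,4S,7S,8S,10R,14R) carrying C7 OH plus C7 CH3
Conditions: MeLi (4 equiv), THF, −78 °C; then H2O
Reagents that add atoms: methyllithium, [Li]C
Why: 1,2-Addition of MeLi to the C7 enone carbonyl of the lactol alkoxide from the exo face, opposite the carbocyclic bridge that spans C4 and C8, puts the new methyl anti and the tertiary hydroxyl syn to C9 (7S).

Step 16
Reactants: 27 1-methyl-1H-imidazole-4-carbaldehyde
Product: 28 (E)-3-(1-methyl-1H-imidazol-4-yl)prop-2-enoic acid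
Conditions: malonic acid, pyridine, piperidine (cat.), 100 °C
Reagents that add atoms: malonic acid, OC(=O)CC(=O)O
Why: Knoevenagel–Doebner condensation with decarboxylation gives the E acrylic acid under thermodynamic control.

Step 17
Reactants: 26 bridged pyranose lactol (1S,4S,7S,8S,10R,14R); 28 (E)-3-(1-methyl-1H-imidazol-4-yl)prop-2-enoic acid
Product: 31 15-O-TBS ether of the target (1S,4R,7S,8S,10R,14R), via Yamaguchi mixed anhydride 29 (not isolated), via furanose lactol 30 (not isolated)
Conditions: 28, 2,4,6-trichlorobenzoyl chloride, Et3N, THF, rt; then 26, DMAP, toluene, rt → 40 °C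
Reagents that add atoms: none
Why: Yamaguchi esterification acylates the only acylable hydroxyl, the secondary C8–OH that is exposed when the pyranose opens and C7–OH re-closes onto the C4 ketone, so the oxa-bridged dihydrofuran lactol is formed by hemiketalisation and trapped, with the 4R configuration dictated by the bridge.

Step 18
Reactants: 31 15-O-TBS ether of the target
Product: 32 target, CNP0196085.1
Conditions: HF·pyridine, pyridine, THF, 0 °C → rt
Reagents that add atoms: none
Why: Buffered fluoride desilylation of the primary allylic TBS ether leaves the lactol, the urocanate ester and all stereocentres unchanged.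

**Compound list**
1 | (E)-4-methylpent-2-enoic acid | CC(C)/C=C/C(=O)O | starting material
2 | (R)-4-benzyl-1,3-oxazolidin-2-one | O=C1N[C@H](Cc2ccccc2)CO1 | starting material
3 | (E)-4-methylpent-2-enoic pivalic anhydride | CC(C)/C=C/C(=O)OC(=O)C(C)(C)C | intermediate (not isolated)
4 | (R)-4-benzyl-3-[(E)-4-methylpent-2-enoyl]-1,3-oxazolidin-2-one | CC(C)/C=C/C(=O)N1[C@H](Cc2ccccc2)COC1=O | intermediate
5 | (R)-4-benzyl-3-[(3R)-3-(propan-2-yl)pent-4-enoyl]-1,3-oxazolidin-2-one | C=C[C@@H](C(C)C)CC(=O)N1[C@H](Cc2ccccc2)COC1=O | intermediate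
6 | (3R)-3-(propan-2-yl)pent-4-en-1-ol | C=C[C@@H](C(C)C)CCO | intermediate
7 | (3R)-5-iodo-3-(propan-2-yl)pent-1-ene | C=C[C@@H](C(C)C)CCI | intermediate
8 | furan-2-carbaldehyde | O=Cc1ccco1 | starting material
9 | (1S)-1-(furan-2-yl)but-3-yn-1-ol | C#CC[C@H](O)c1ccco1 | intermediate
10 | dilithium alkoxide/acetylide of 9 | [Li]C#CC[C@H](O[Li])c1ccco1 | intermediate (not isolated)
11 | (1S,7R)-1-(furan-2-yl)-7-(propan-2-yl)non-8-en-3-yn-1-ol | C=C[C@@H](C(C)C)CCC#CC[C@H](O)c1ccco1 | intermediate
12 | (1S,3Z,7R)-1-(furan-2-yl)-4-methyl-7-(propan-2-yl)nona-3,8-dien-1-ol | C=C[C@@H](C(C)C)CC/C(C)=C\C[C@H](O)c1ccco1 | intermediate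
13 | ethyl 2-[(tert-butyldimethylsilyl)oxy]acetate | CCOC(=O)CO[Si](C)(C)C(C)(C)C | starting material
14 | 2-[(tert-butyldimethylsilyl)oxy]-N-methoxy-N-methylacetamide | CON(C)C(=O)CO[Si](C)(C)C(C)(C)C | intermediate
15 | lithium alkoxide of 12 lithiated at the free furan α-carbon | C=C[C@@H](C(C)C)CC/C(C)=C\C[C@H](O[Li])c1ccc([Li])o1 | intermediate (not isolated)
16 | 2-[(tert-butyldimethylsilyl)oxy]-1-{5-[(1S,3Z,7R)-1-hydroxy-4-methyl-7-(propan-2-yl)nona-3,8-dien-1-yl]furan-2-yl}ethan-1-one | C=C[C@@H](C(C)C)CC/C(C)=C\C[C@H](O)c1ccc(o1)C(=O)CO[Si](C)(C)C(C)(C)C | intermediate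
17 | bis(bromomagnesium) dialkoxide of the vinyl adduct of 16 | C=C[C@@H](C(C)C)CC/C(C)=C\C[C@H](O[Mg]Br)c1ccc(o1)C(O[Mg]Br)(C=C)CO[Si](C)(C)C(C)(C)C | intermediate (not isolated)
18 | (1S,3Z,7R)-1-{5-[(2RS)-1-[(tert-butyldimethylsilyl)oxy]-2-hydroxybut-3-en-2-yl]furan-2-yl}-4-methyl-7-(propan-2-yl)nona-3,8-dien-1-yl acetate | C=C[C@@H](C(C)C)CC/C(C)=C\C[C@H](OC(C)=O)c1ccc(o1)C(O)(C=C)CO[Si](C)(C)C(C)(C)C | intermediate
19 | 14-membered (2,5)-furanophane: carbocycle C1–C14 with C4–C7 as the furan, E-C1=C2, Z-C10=C11(CH3), C3 OH and CH2OTBS (3RS), C8 OAc (8S), C14 isopropyl (14R) | CC(C)[C@H]1CC/C(C)=C\C[C@H](OC(C)=O)c2ccc(o2)C(O)(CO[Si](C)(C)C(C)(C)C)/C=C/1 | intermediate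
20 | C1–C3 allyl cation of 19 (charge drawn at C3, delocalised to C1 and the furan) | CC(C)[C@H]1CC/C(C)=C\C[C@H](OC(C)=O)c2ccc(o2)[C+](CO[Si](C)(C)C(C)(C)C)/C=C/1 | intermediate (not isolated)
21 | C11 tertiary cation after C1–C10 bond formation | C[C+]1CC[C@H](C(C)C)[C@H]2/C=C(/CO[Si](C)(C)C(C)(C)C)c3ccc(o3)[C@@H](OC(C)=O)C[C@@H]12 | intermediate (not isolated)
22 | furan-bridged tricycle: ring A (C11=C12) cis-fused to the ten-membered ring, Z-C2=C3, furan C4–C7, C15 OTBS, C8 OAc; 1S,8S,10R,14R | CC1=CC[C@H](C(C)C)[C@H]2/C=C(/CO[Si](C)(C)C(C)(C)C)c3ccc(o3)[C@@H](OC(C)=O)C[C@@H]12 | intermediate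
23 | as 22 with free C8 OH; 1S,8S,10R,14R | CC1=CC[C@H](C(C)C)[C@H]2/C=C(/CO[Si](C)(C)C(C)(C)C)c3ccc(o3)[C@@H](O)C[C@@H]12 | intermediate
24 | (5Z)-4,7-dione with free C8 OH (ring-opened furan) | CC1=CC[C@H](C(C)C)[C@H]2/C=C(/CO[Si](C)(C)C(C)(C)C)C(=O)/C=C\C(=O)[C@@H](O)C[C@@H]12 | intermediate (not isolated)
25 | bridged hydroxypyranone: C4 lactol (OH) joined by O to C8, C5=C6, C7 ketone; 1S,4S,8S,10R,14R | CC1=CC[C@H](C(C)C)[C@H]2/C=C(/CO[Si](C)(C)C(C)(C)C)[C@]3(O)C=CC(=O)[C@@H](O3)C[C@@H]12 | intermediate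
26 | bridged pyranose lactol with C7 (OH)(CH3); 1S,4S,7S,8S,10R,14R | CC1=CC[C@H](C(C)C)[C@H]2/C=C(/CO[Si](C)(C)C(C)(C)C)[C@]3(O)C=C[C@](C)(O)[C@@H](O3)C[C@@H]12 | intermediate
27 | 1-methyl-1H-imidazole-4-carbaldehyde | Cn1cnc(C=O)c1 | starting material
28 | (E)-3-(1-methyl-1H-imidazol-4-yl)prop-2-enoic acid | Cn1cnc(/C=C/C(=O)O)c1 | intermediate
29 | (E)-3-(1-methyl-1H-imidazol-4-yl)prop-2-enoic 2,4,6-trichlorobenzoic anhydride | Cn1cnc(/C=C/C(=O)OC(=O)c2c(Cl)cc(Cl)cc2Cl)c1 | intermediate (not isolated)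
30 | furanose tautomer of 26: 4,7-oxa-bridged lactol with free C8 OH; 1S,4R,7S,8S,10R,14R | CC1=CC[C@H](C(C)C)[C@H]2/C=C(/CO[Si](C)(C)C(C)(C)C)[C@@]3(O)C=C[C@](C)(O3)[C@@H](O)C[C@@H]12 | intermediate (not isolated)
31 | 15-O-TBS ether of the target | CC1=CC[C@H](C(C)C)[C@H]2/C=C(/CO[Si](C)(C)C(C)(C)C)[C@@]3(O)C=C[C@](C)(O3)[C@@H](OC(=O)/C=C/c3cn(C)cn3)C[C@@H]12 | intermediate
32 | CNP0196085.1 | CC1=CC[C@H](C(C)C)[C@H]2/C=C(/CO)[C@@]3(O)C=C[C@](C)(O3)[C@@H](OC(=O)/C=C/c3cn(C)cn3)C[C@@H]12 | target

**Step count**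
Total: 18 steps. Longest linear sequence: 15 steps (1–4, 6, 7, 9–15, 17, 18).

**Three steps most likely to fail**

Step 12 (transannular cation–olefin closure). Risks are E1 loss of the C14 proton (which would also erode C14), formation of the exocyclic alkene, and strain in the furanophane. The fallback sets out from 19 and returns at 22. Oxidative 1,3-transposition of the tertiary allylic alcohol (TEMPO oxoammonium tetrafluoroborate, MeCN) gives the macrocyclic (2Z)-dienone with a C1 ketone F1. A Me2AlCl-promoted transannular carbonyl-ene reaction (C10=C11 as ene, C1=O as enophile, hydrogen taken from C12) then forms the C1–C10 bond and the C11=C12 alkene in a concerted way and gives the tricyclic C1 tertiary alcohol F2. Ionic hydrogenation (Et3SiH, CF3CO2H, CH2Cl2, −40 °C) delivers hydride to C1 from the convex face, anti to the C9 bridge, and gives 22.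

Step 11 (ring-closing metathesis onto a vinyl group on a fully substituted carbinol). The fallback sets out from 12 and returns at 22. Dianion 15 is acylated with N-methoxy-N-methylacrylamide to give the furyl vinyl ketone F3. Metathesis of this unhindered enone/vinyl pair with the same ruthenium catalyst gives the macrocyclic (E)-enone F4. Dimethylsulfonium methylide (Me3S+ I−, KN(SiMe3)2, THF) adds 1,2 to give the spiro vinyl epoxide F5, and Ac2O/pyridine gives its C8 acetate F6. Sc(OTf)3 opens the epoxide to the same C1–C3 allyl cation, and transannular closure gives the tricyclic C15 alcohol F7. TBSCl/imidazole converts F7 into 22.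

Step 15 (MeLi on an unprotected lactol that can open to an ene-dione). The fallback sets out from 25 and returns at 26. MeOH/PPTS converts the lactol into the methyl pyranoside F8, which can no longer ring-open. MeLi then adds to the C7 ketone from the same exo face to give the tertiary alcohol methyl pyranoside F9. PPTS in acetone/H2O hydrolyses the ketal to 26.

**Further compounds**
F1 | step 12 | macrocyclic (2Z,10Z)-dienone: C1 ketone, C2=C3(CH2OTBS)–furan, C8 OAc (8S,14R) | CC(C)[C@H]1CC/C(C)=C\C[C@H](OC(C)=O)c2ccc(o2)/C(CO[Si](C)(C)C(C)(C)C)=C\C1=O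
F2 | step 12 | furan-bridged tricycle with tertiary C1 OH (C1 epimers), C11=C12, C8 OAc, C15 OTBS | CC1=CC[C@H](C(C)C)C2(O)/C=C(/CO[Si](C)(C)C(C)(C)C)c3ccc(o3)[C@@H](OC(C)=O)C[C@@H]12
F3 | step 11 | 1-{5-[(1S,3Z,7R)-1-hydroxy-4-methyl-7-(propan-2-yl)nona-3,8-dien-1-yl]furan-2-yl}prop-2-en-1-one | C=C[C@@H](C(C)C)CC/C(C)=C\C[C@H](O)c1ccc(o1)C(=O)C=C
F4 | step 11 | 14-membered (2,5)-furanophane (1E)-en-3-one with free C8 OH (8S,14R) | CC(C)[C@H]1CC/C(C)=C\C[C@H](O)c2ccc(o2)C(=O)/C=C/1
F5 | step 11 | spiro C3–C15 vinyl epoxide of F4 (C3 epimers), free C8 OH | CC(C)[C@H]1CC/C(C)=C\C[C@H](O)c2ccc(o2)C3(CO3)/C=C/1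
F6 | step 11 | C8 acetate of F5 | CC(C)[C@H]1CC/C(C)=C\C[C@H](OC(C)=O)c2ccc(o2)C3(CO3)/C=C/1
F7 | step 11 | furan-bridged tricycle with free C15 OH and C8 OAc (1S,2Z,8S,10R,14R) | CC1=CC[C@H](C(C)C)[C@H]2/C=C(/CO)c3ccc(o3)[C@@H](OC(C)=O)C[C@@H]12
F8 | step 15 | methyl pyranoside (C4 OCH3) of 25 | CC1=CC[C@H](C(C)C)[C@H]2/C=C(/CO[Si](C)(C)C(C)(C)C)[C@]3(OC)C=CC(=O)[C@@H](O3)C[C@@H]12
F9 | step 15 | methyl pyranoside (C4 OCH3) of 26 | CC1=CC[C@H](C(C)C)[C@H]2/C=C(/CO[Si](C)(C)C(C)(C)C)[C@]3(OC)C=C[C@](C)(O)[C@@H](O3)C[C@@H]12
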